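(Readings and results are simulated for substances that don't exist; noise was put on by code.)

A small charge of G, 5 mol% on X, has to carry a flask of X over to Q while G itself goes over to J. Three flasks differ in temperature, and two earlier runs are at hand.

| flask | X | G | temperature | remark | time |
|---|---|---|---|---|---|
| winter | 1 M | 3.4 mol% | 45 °C | run made earlier |  |
| dawn | 1 M | 7.5 mol% | 65 °C | run made earlier |  |
| theta | 1.0 M | 5 mol% | 50 °C |  | 6.0 min |
| alpha | 1.0 M | 5 mol% | 80 °C |  | 6.0 min |
| delta | 1.0 M | 5 mol% | 65 °C |  | 6.0 min |

- winter (time / min: Q / %): 0.667: 33; 1.33: 46; 2.00: 61; 3.00: 70; 4.00: 76
- dawn (time / s: Q / %): 10.0: 40; 15.0: 51; 30.0: 65; 60.0: 75; 120: 80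

(standard deviation of a reading: 1.5 percentage points)

- which flask leads in amount of Q, in percent of the X charged ("all alike" within 1.5 percentage points) (theta / alpha / delta / all alike)
- how much Q is there at the end, in percent of the X charged: theta
- how much Q is there at the end, in percent of the X charged: alpha
- how much Q is there at the end, in percent of the X charged: delta

- what may be going on: X -> L; G -> J; X + G -> G + Q

The bench rule says that catalyst and heat buy speed and leave the end where it is. For speed the runs obey: dawn, with more G and more heat, stands at 40 % after 10.0 s, and winter at 33 % after 0.667 min, so dawn climbs faster than winter. By that rule alpha, hotter than the other two, should lead.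

Now I follow one molecule of X. At each moment it may meet live G, a pseudo-first-order step at a given [G], and each stretch of that life takes the same fraction of the X still there. The step G -> J has no X in it, so at one temperature the summed life of G grows in proportion to the charge. Dawn's reach, 1.61, the natural log of one over the share of X not turned into Q, is read at 120 s. Winter's is 1.43, read at 4.00 min. Both are readings with their scatter, and X lost to L counts as not reached. Neither reading need be a full reach, so I look at the last doubling of time. Winter's reach at 2.00 min is 0.942, and the stretch up to 4.00 min adds a fraction 0.516 of that. Dawn's reach at 60.0 s is 1.39, and the stretch up to 120 s adds a fraction 0.161, smaller than winter's, so I take dawn's reach as read and extend winter's. The step G -> J takes a steady fraction of G per minute, so each equal stretch should add the same fraction of the stretch before, which sums to a full reach of 1.94 for winter.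

Here the rule ends: dawn holds 2.21 times winter's G but 0.830 times its full reach. Per unit of G, dawn at 65 °C reaches less than winter at 45 °C, by a factor 0.375.

I scale by loading and carry that factor smoothly in temperature, treating each flask as having its full reach at 6.0 min, an assumption that puts theta too high if its G is still alive then. That gives 89.3 % for theta, 65.8 % for delta and 40.2 % for alpha, so theta leads.

The forecast also names theta, with 87 % there, below my figure, and with 71 % for delta and 50 % for alpha, both above mine: “Heating therefore favours death and X→L over Q.”

The flasks give 87.0 % in theta, 64.9 % in delta and 41.0 % in alpha, so theta leads.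

    X → L (k = 0.0244 s⁻¹, Ea = 102 kJ mol⁻¹)
    G → J (k = 0.122 s⁻¹, Ea = 89.0 kJ mol⁻¹)
    X + G → G + Q (k = 1.59 M⁻¹ s⁻¹, Ea = 44.0 kJ mol⁻¹)
    (constants at 80 °C)

Alpha's own result gives a reach of 0.528. A neighbouring flask is alpha with 12 mol% of G in place of 5 mol%, so its reach should be 1.27, which reckons to 71.9 % of Q, and that flask ends at 70.1 %.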